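A small charge is where we begin. In the south run, with G at 0.047 M, X reads 41 % at 40.0 min and has fallen to 33 % by 80.0 min, so something consumes it.

| setting | south-west | north | south | flask |
|---|---|---|---|---|
| G | 0.094 M | 0.094 M | 0.047 M | 0.094 M |
| Q | 0.75 equiv | 1.1 equiv | 1.5 equiv | 1.50 equiv |
| remark | run made earlier | run made earlier | run made earlier |  |
| time |  |  |  | 2.0 h |
| volume of the second phase over the first |  |  |  | 2.0 |

| run | time / min | X / % |
|---|---|---|
| south-west | 6.00 | 16 |
| south-west | 10.0 | 24 |
| south-west | 15.0 | 28 |
| south-west | 25.0 | 32 |
| south-west | 40.0 | 39 |
| south-west | 80.0 | 40 |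
| north | 6.00 | 20 |
| north | 10.0 | 30 |
| north | 15.0 | 35 |
| north | 25.0 | 39 |
| north | 40.0 | 44 |
| north | 80.0 | 43 |
| south | 6.00 | 19 |
| south | 10.0 | 26 |
| south | 20.0 | 38 |
| south | 40.0 | 41 |
| south | 80.0 | 33 |

(readings scatter by 1.5 percentage points)

* time up to 2.0 h at which X stands highest
* the amount of X, in percent of the G charged, at that time

- for X the Z are counted in
- in the second phase: Q; everything else is in the first
- charges count per volume of the first phase; a concentration in a rate is the amount of a species over the volume of its own phase; every rate counts per litre of the first phase
- as a solid, counted per litre of solution: Z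
- the earlier runs were read with a standard deviation of 1.5 percentage points
- steps under discussion: L <-> Q; G + L -> X; Z <-> X; L + X -> D
- the earlier runs hold the two phases in the same ratio of volumes as the flask asked about

We take the steps G + L → X and L + X → D. Both use L, so L cancels when we divide the rate of making X by the rate of using it. Let S, the selectivity factor, be the rate constant of L + X over that of G + L. Then making over using equals [G]/(S[X]), and total X stands highest when dissolved [X]/[G] equals the inverse of S, however L is supplied.

Without crystals, the top as a fraction y of the G charged is S raised to the power S/(one minus S). For S near one this inverts to S ≈ one minus 2(one plus ln y). The south reading then gives S = 0.783, a reading with its scatter.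

But the flask has twice the south charge, so the same yield would mean 0.0385 M of X, and the north run, with the flask's G but 1.1 equiv of Q, reads 44 %. Perhaps some X is hiding as Z, out of reach of L. We therefore commit to the middle of the two readings, 42.5 %.

For the time, the flask has the south run's equivalents at double the charge, so bimolecular steps should halve the south time to 0.333 h. But if the transfer of Q to L is first order in Q, its own time does not halve with the charge, so we take 0.333 h as the early end.

The forecast says 0.42 h and 45 %, later and higher than ours: “Extra Q therefore mainly speeds things up rather than raising the yield”.

The flask peaks at 0.368 h with 41.9 %, on this scheme: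

    L ⇌ Q, rate k1*([L] - [Q]/K1) per volume of the first phase (partition coefficient = 0.600, kL = 0.220 min⁻¹)
    G + L → X (k = 2.00 L mol⁻¹ min⁻¹)
    Z ⇌ X, rate k3*(cs3 - [X]) while solid is left; crystals form when [X] > cs3 (solubility = 35.0 mM, k = 12.0 min⁻¹)
    L + X → D (k = 1.60 L mol⁻¹ min⁻¹)

At that time the flask holds G 29.8 % and X 41.9 %, of which Z is 4.71 %. Dissolved X over G is thus 1.25, against the inverse of S, 1.28. In the neighbour flask charged with 0.23 M of G, the end holds G 1.62 % and X 48.9 %, of which Z is 33.6 %. Making over using there is 0.136, so X is falling, and its top had been 62.9 %.

The earlier runs and the new flask were generated by integration from invented constants.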